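The runs are calculated with made-up constants; the scatter is artificial.

1. Thursday's flask could not be short of coupling partner if each partner made one target and nothing else: at the last reading, 90.0 min, target stood at 54.8%, and that took 36.5% of the partner charged. Yet target then rose at 0.162 of its pace between the first and fourth readings.

| setting | Thursday's | Sunday's | flask |
|---|---|---|---|
| substrate | 0.25 M | 0.12 M | 0.25 M |
| coupling partner | 1.5 equiv | 1.5 equiv | 1.50 equiv |
| catalyst | 5.2 mol% | 5.2 mol% | 5.2 mol% |
| temperature | 25 °C | 10 °C | 25 °C |
| remark | the very flask that is asked about, followed so far | run made earlier |  |
| time |  |  | 2.5 h |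

- Thursday's (time / min: target / %): 8.00: 17.8; 12.0: 24.3; 15.0: 27.9; 25.0: 36.7; 40.0: 44.3; 60.0: 49.4; 90.0: 54.8
- Sunday's (time / min: target / %): 15.0: 7.0; 30.0: 10.9; 50.0: 16.2; 60.0: 18.9; 80.0: 22.2; 120: 30.0

(each reading ± 0.5 percentage points)

- alder: at 2.5 h take out 90% of the target then present, then wait 2.5 h
- elm: at 2.5 h add catalyst, 100% of the amount charged, then wait 2.5 h
- ash: at 2.5 h raise the temperature by 15 K, then wait 2.5 h
- birch: change nothing and wait 2.5 h more
- larch: at 2.5 h add coupling partner, 100% of the amount charged, then wait 2.5 h

- target taken out counts as made
- the analysis behind the earlier runs scatters by 0.5 percentage points, standard deviation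
- additions bring no volume worth counting

1. target, in percent of the substrate first charged, at 2.5 h
2. the option that brings most further target ("none" if no option brings more than 2 percentage points) (alder / elm / ash / birch / larch / none)
3. target present, with what was taken out counted in, in percent of the substrate first charged, after birch
4. target present, with what was taken out counted in, in percent of the substrate first charged, after larch

2. I turned the question round. Elm could beat larch if catalyst was dead at 2.5 h with partner still standing. Larch could win if partner was leaving by a path the readings did not show, and that was one route to a larch win among others. Sunday's run, with c(substrate) about half of Thursday's and colder, differs from Thursday's in two settings, so I did not use it to part the stories. I bet on lost partner, knowing it was a bet.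

3. I divided the rate of partner spending by the rate of target making, so that time dropped out. If the charge was spent by the last reading, this gives 2.74: the partner bill, partner spent per target made. The elm story needs a bill near 1.

4. At that bill, larch's second charge buys 54.8% of the substrate, more than the 45.2% not yet target at that reading. So I expected larch to win and to take the flask close to complete.

5. The forecast held otherwise: “The catalyst is therefore dying”. It gave 58% now, elm as best, 58.8% after birch and 60% after larch.

6. The flask gave 59.8% now, 62.6% after birch and 93.0% after larch, and larch brought most, 33 percentage points.

    substrate + coupling partner + catalyst → target + catalyst, rate k1*[substrate]*[coupling partner]*[catalyst]/(1 + ([substrate]/sat1)) (0.193 M, k = 14.9 M⁻² min⁻¹, Ea = 39.0 kJ mol⁻¹)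
    2 substrate → self-condensation product (k = 6.26 × 10⁻⁵ M⁻¹ min⁻¹, Ea = 94.0 kJ mol⁻¹)
    2 coupling partner → homo dimer (k = 0.0886 M⁻¹ min⁻¹, Ea = 65.0 kJ mol⁻¹)
    (constants at 25 °C)

In this flask, target making and the loss of partner to homo dimer ran together while partner lasted: half of each step's turnover up to 2.5 h was done by 0.288 h and 0.120 h respectively, and partner stood at 7.79% by 1.25 h. By 2.50 h partner, the limiting reagent, stood at 2.31% with substrate at 40.1%, and catalyst held at 100%, so the bill was 2.45.

For the neighbour flask with substrate at 0.42 M, the bill of 2.74 gives 54.8% target. The computed flask reached 69.3% with 0.33% of its partner left, a bill of 2.16.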